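I read this flask at 2.0 h, and Wednesday's run has a reading at that hour.

| setting | Sunday's | Wednesday's | flask |
|---|---|---|---|
| Ej | 0.21 M | 0.32 M | 0.43 M |
| Wy | 25 mM (held) | 25 mM (held) | 25 mM (held) |
| remark | run made earlier | run made earlier |  |
| time |  |  | 2.0 h |

- Sunday's (time / h: VyWu / %): 0.200: 2.3; 0.333: 5.3; 0.417: 6.2; 0.667: 9.1; 1.00: 12.0; 1.50: 14.6; 2.50: 17.9
- Wednesday's (time / h: VyWu / %): 0.333: 2.5; 0.667: 6.2; 1.00: 7.8; 1.33: 9.5; 1.50: 9.7; 2.00: 10.8; 2.50: 12.0

(standard deviation of a reading: 0.3 percentage points)

- given per volume of solution although it is solid: Ej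
- at the start none of Wu is dissolved
- the earlier runs were read with a standard deviation of 0.3 percentage points
- steps that have been proposed: Vy + Wu -> VyWu; Wu + VyWu -> WuVyWu; Wy <-> Wu; VyWu -> Gu; Ej <-> Vy
- at the start none of Ej is in solution

- dawn: doubling the saturation concentration of Wy, all else as stated
- summer: doubling the transfer coefficient of Wy, all else as stated
- autumn: doubling the solubility of Ej, all else as stated
- noon: doubling the dissolution coefficient of Ej, all else as stated

* amount of VyWu at 2.0 h, in percent of the Ej charged
* the change that raises the amount of VyWu at 2.0 h, in percent of the Ej charged most ("none" if none brings more than 2 percentage points) (dawn / summer / autumn / noon / none)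
* amount of VyWu at 2.0 h, in percent of the Ej charged, after summer

But Wednesday's percent is a percent of its own charge, and this flask holds more Ej, so I don't carry the percent over. Percent times charge gives 34.6 mM for Wednesday's run; I call this the molar make c, the VyWu standing per volume of solution at a given hour.

Does c ignore the charge? At 1.00 h Sunday's run gives 25.2 mM and Wednesday's 25.0 mM, nearly equal, though the charges stand 1.52-fold apart. So across these two charges the make reads as zero order in Ej.

So I divide by this flask's charge and get 8.05%, give or take 0.22 percentage points from the scatter of that one reading. But 0.43 M lies beyond both runs, so this is an extrapolation.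

The forecast says 8% (7.6% to 8.5%), names autumn as the best change, and puts summer at 10.3% (8% to 14%), holding that “the product does not depend on the Ej charge”.

The flask gives 8.12%, which is a molar make of 34.9 mM. The best change is autumn, at 12 points, but summer gives 5.17%, below the forecast's range. At 2.00 h this flask holds 17.7% WuVyWu beside 8.12% VyWu.

    Vy + Wu → VyWu (k = 8.88 /M/min)
    Wu + VyWu → WuVyWu (k = 3.65 /M/min)
    Wy ⇌ Wu, rate k3*(csat - [Wu]) (kL = 0.102 /min)
    VyWu → Gu (k = 0.00337 /min)
    Ej ⇌ Vy, rate k5*(cs5 - [Vy]) while solid is left; crystals form when [Vy] > cs5 (solubility = 0.110 M, k = 0.0120 /min)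

Sunday's charge of 0.21 M, taken to 2.0 h, has by c the share 16.5%, and without the scatter that charge stands at 16.6% at that hour.

(The earlier runs and the new flask were computed for an exercise; noise was put on by code.)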